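## Structural features

The target is a flavone: a benzo ring A fused to a 4-pyranone ring C (O1, C2, C3, C4, C4a, C8a), with aryl ring B on C2. It has no stereocentres. Ring C is fully substituted, and C3 carries a methyl ether next to the C4 carbonyl. Six oxygens sit on the periphery, and only two are free phenols: C6-OH, flanked by the C7 methoxy group and para to O1, and C5'-OH, flanked by the C4' methoxy group and para to the C2' methoxy group. Rings A and B are the same unit joined in two ways. Each is a 2,4,5-trioxygenated phenyl group (C4a/O1/C7-OMe/C6-OH and C1'/C2'-OMe/C4'-OMe/C5'-OH), so both can come from one 4-alkoxy-3-methoxyphenol. The feature the key step exploits is that C4a is ortho to O1 and para to the C7 methoxy group, while C5 and C8 carry hydrogen. C4a is therefore the most nucleophilic and least hindered carbon of a ring A phenol that has no carbon substituent at all. The fragile points are the C3 methoxy group (chelation-assisted cleavage by strong Lewis acids), the electron-rich hydroquinone-type phenols (oxidation once free), and the pyranone (opened by strong base). The real difficulty is to tell two hydroxyl groups from four methyl ethers on two near-identical rings and to build the fully substituted pyranone with C3 already a methyl ether.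

## Logic of the disconnections

**13 to 12.** The two O–CH2Ph bonds at O6 and O5' are cut. Both free phenols are then one protecting group, installed once in 1 and removed at the end. The forward step must remove benzyl without reducing the C2=C3 bond or the C4 carbonyl.

**12 to 10 (through 11).** The C4–C4a bond is cut, which opens ring C at carbon and not at O1. C4a is the carbon of ring A where an acylium ion is expected to attack (para to the C7 methoxy group, ortho to O1). Ring A becomes a plain aryloxy group and ring C an open 3-aryloxy-2-methoxyacrylic acid whose double-bond geometry need not be controlled. The forward step must ionise the C4 acid without cleaving the O1–C2 vinyl ether, and must close on C4a in preference to C8, to ring B, or to the 2'-methoxy oxygen.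

**10 to 9.** The C4–OH bond is cut, so C4 goes back one oxidation level to an aldehyde. That makes the preceding union a substitution on a strongly activated vinylogous acid chloride. The forward oxidation must spare the electron-rich rings and the enol ether.

**9 to 8 and 3.** The O1–C2 bond is cut. The two halves of the molecule separate, and ring A appears as 3, which carries no carbon substituent. The forward step is an addition–elimination at C2, which is deactivated by the C3 methoxy group and ring B. The aldehyde at C4 has to provide the activation.

**8 to 6 (through 7).** The C3–C4 bond and the C2–Cl bond are cut. C4 is added as one carbon to the methylene of 6 while the ketone oxygen at C2 is exchanged for chloride in the same operation. This takes the whole C2–C3–C4 chain back to a two-carbon ketone that already holds the C3 methoxy group. The forward step must formylate at C3 and not on ring B.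

**6 to 4 and 5.** The C1'–C2 bond is cut. The position para to one methoxy group and ortho to the other in 4 is the only doubly activated, unhindered carbon. The forward acylation must leave the benzyl ether and the methoxy group ortho to the new ketone intact.

**4 to 3.** The O2'–CH3 bond is cut. Ring B and ring A now come from the same phenol, whose hydroxyl becomes O1 in one half and the C2' methoxy oxygen in the other.

**3 to 1 (through 2).** The aryl C–O bond is traced back to the aryl–CHO bond of 1. In 1 the benzyl ether already marks the oxygen that ends as C6-OH and C5'-OH, so the differentiation of the oxygens is bought with the starting material.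

## Other disconnections considered

**Alternative 1:** the first route that comes to mind cuts O1–C2 and the C3–O bond. Acetophenone A1 (from 3 by acetylation and Fries rearrangement) and aldehyde A2 (from 4 by formylation) would be condensed to the 2'-hydroxychalcone A3. Algar–Flynn–Oyamada oxidation would give flavonol A4, and methylation of its C3 hydroxyl would give 12. The route is viable and has the same step count. The chosen plan is preferred on mechanistic grounds. The peroxide step must attack an enone whose β-carbon is deactivated and shielded by the 2,4-dialkoxyaryl ring, and the partition between flavonol, aurone and dihydroflavonol pathways is delicate there. The C3 oxygen also arrives as a free flavonol hydroxyl needing a separate methylation, whereas the chosen plan carries it as a methyl ether from 5 onwards.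

**Alternative 2:** the symmetry of the two rings suggests cutting C4–C4a and C2–C1' together. Two molecules of 4 would be joined by double Friedel–Crafts acylation with methoxymalonyl dichloride A5 to the symmetrical diketone A6. Demethylative ring closure through either of its two equivalent ortho methoxy groups would then give 12. This is shorter on paper. It is rejected because the intermediate β-ketoacyl chloride has an ortho methoxy oxygen placed to lactonise to the 4-hydroxycoumarin A7 before a second arene is acylated. The ring closure would also have to remove exactly one of two equivalent methyl groups while sparing the chelation-prone C3 methoxy group and two benzyl ethers.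

**Alternative 3:** an aryne could deliver C4a and O1 to ring A in one operation (cuts at C4–C4a and O1–C8a). Aryne A9, generated from silyl triflate A8, would insert into the C–O bond of chloro acid A10. The resulting phenoxide would displace chloride at C2 to give 12. The structure argues against it. The carbons flanking the triple bond of A9 (future C5 and C8) both carry hydrogen, and the only bias is a benzyloxy versus a methoxy group in remote positions. The carboxylate should therefore add to either end and give 12 together with its regioisomer A11. A8 would also cost several steps from 3. The chosen plan forms the same C4–C4a bond with the regiochemistry dictated by the para methoxy group.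

Key step: step 7

Assumption: 8, 9 and 10 are carried forward as mixtures of C2=C3 geometric isomers; this should be harmless because the cationic intermediate of step 7 can rotate about that bond. Phenol 3 is divided, one part going to step 2 and one to step 5.

## Route

Step 1
Reactants: 1 4-(benzyloxy)-3-methoxybenzaldehyde
Product: 3 4-(benzyloxy)-3-methoxyphenol, via aryl formate 2 (not isolated)
Conditions: mCPBA, CH2Cl2, 0 °C → rt; NaHCO3 wash; then K2CO3 (cat.), MeOH, rt
Reagents that add atoms: mCPBA, OOC(=O)c1cccc(Cl)c1
Why: Baeyer–Villiger (Dakin-type) oxidation; the electron-rich aryl group with a para alkoxy donor migrates in preference to hydrogen, and the formate is cleaved by methanolysis.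

Step 2
Reactants: 3 4-(benzyloxy)-3-methoxyphenol
Product: 4 1-(benzyloxy)-2,4-dimethoxybenzene
Conditions: MeI, K2CO3, acetone, reflux
Reagents that add atoms: iodomethane, CI
Why: Williamson etherification of the only free hydroxyl; this turns the ring A phenol into the ring B arene.

Step 3
Reactants: 4 1-(benzyloxy)-2,4-dimethoxybenzene; 5 methoxyacetyl chloride
Product: 6 1-[5-(benzyloxy)-2,4-dimethoxyphenyl]-2-methoxyethan-1-one
Conditions: SnCl4, CH2Cl2, −20 → 0 °C
Reagents that add atoms: none
Why: Friedel–Crafts acylation at the one carbon that is para to one methoxy group and ortho to the other; the carbon between the two methoxy groups is hindered and the carbon next to the benzyloxy group has a single donor. A mild Lewis acid at low temperature should spare the benzyl ether.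

Step 4
Reactants: 6 1-[5-(benzyloxy)-2,4-dimethoxyphenyl]-2-methoxyethan-1-one
Product: 8 3-[5-(benzyloxy)-2,4-dimethoxyphenyl]-3-chloro-2-methoxyprop-2-enal (mixture of geometric isomers), via chloro-iminium salt 7 (not isolated)
Conditions: POCl3, DMF, 0 → 60 °C; then ice–water
Reagents that add atoms: N,N-dimethylformamide, CN(C)C=O; phosphoryl chloride, O=P(Cl)(Cl)Cl; water, O
Why: Vilsmeier–Haack–Arnold chloroformylation of an enolisable aryl ketone. The enol is formylated at the methylene carbon, the resulting enaminone oxygen is activated and displaced by chloride, and water hydrolyses the iminium ion; ring B is deactivated towards the reagent by its own carbonyl group.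

Step 5
Reactants: 8 3-[5-(benzyloxy)-2,4-dimethoxyphenyl]-3-chloro-2-methoxyprop-2-enal; 3 4-(benzyloxy)-3-methoxyphenol
Product: 9 3-[4-(benzyloxy)-3-methoxyphenoxy]-3-[5-(benzyloxy)-2,4-dimethoxyphenyl]-2-methoxyprop-2-enal (mixture of geometric isomers)
Conditions: K2CO3, DMF, rt → 60 °C
Reagents that add atoms: none
Why: Nucleophilic vinylic substitution by addition–elimination on a β-chlorovinyl aldehyde, a vinylogous acid chloride; the aldehyde stabilises the intermediate enolate and chloride leaves to form the O1–C2 bond.

Step 6
Reactants: 9 3-[4-(benzyloxy)-3-methoxyphenoxy]-3-[5-(benzyloxy)-2,4-dimethoxyphenyl]-2-methoxyprop-2-enal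
Product: 10 3-[4-(benzyloxy)-3-methoxyphenoxy]-3-[5-(benzyloxy)-2,4-dimethoxyphenyl]-2-methoxyprop-2-enoic acid (mixture of geometric isomers)
Conditions: NaClO2, NaH2PO4, 2-methyl-2-butene, t-BuOH–H2O, rt
Reagents that add atoms: sodium chlorite, [Na+].[O-]Cl=O
Why: Pinnick oxidation; chlorous acid oxidises only the aldehyde, and the alkene scavenger removes the hypochlorous acid that would otherwise chlorinate the electron-rich rings and the enol ether.

Step 7
Reactants: 10 3-[4-(benzyloxy)-3-methoxyphenoxy]-3-[5-(benzyloxy)-2,4-dimethoxyphenyl]-2-methoxyprop-2-enoic acid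
Product: 12 6-(benzyloxy)-2-[5-(benzyloxy)-2,4-dimethoxyphenyl]-3,7-dimethoxy-4H-chromen-4-one, via mixed trifluoroacetic anhydride 11 (not isolated)
Conditions: TFAA, CH2Cl2, 0 °C → rt
Reagents that add atoms: trifluoroacetic anhydride, O=C(OC(=O)C(F)(F)F)C(F)(F)F (its atoms are carried by 11 only and are lost again on the way to 12)
Why: TFAA converts 10 into the mixed anhydride 11, which should ionise readily because the acylium ion is a vinylogous oxocarbenium/ketene hybrid stabilised by O1 and by the 2,4-dialkoxyphenyl ring. In that hybrid the C2–C3 bond has single-bond character, so both geometric isomers of 10 should funnel into the conformer that holds the acyl carbon over ring A. Ring A attacks through the carbon ortho to O1 and para to its methoxy group (future C4a), and loss of a proton gives the aromatic 4-pyranone. This is an intramolecular Friedel–Crafts acylation, the ring-closing event of the Simonis chromone synthesis and of the classical cyclisation of 3-aryloxycinnamic acids to flavones. Ring C is closed at carbon as a six-membered ring, 6-exo-dig at the acylium carbon, and no stereocentre is formed. Of the two ortho carbons of ring A, the one para to methoxy is the more nucleophilic and the less hindered, the other lying between two oxygens. Closure on ring B would need a five-membered indenone through a carbon with a single ortho donor, and attack by the 2'-methoxy oxygen gives only a methyloxonium ion that should revert, since trifluoroacetate is too weak a nucleophile to take the methyl group. The chloride-free, weakly acidic medium is chosen so that nothing is present to dealkylate that oxonium ion, the benzyl ethers or the C3 methoxy group.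

Step 8
Reactants: 12 6-(benzyloxy)-2-[5-(benzyloxy)-2,4-dimethoxyphenyl]-3,7-dimethoxy-4H-chromen-4-one
Product: 13 6-hydroxy-2-(5-hydroxy-2,4-dimethoxyphenyl)-3,7-dimethoxy-4H-chromen-4-one (6,5'-dihydroxy-3,7,2',4'-tetramethoxyflavone)
Conditions: H2 (1 atm), Pd/C, EtOAc–MeOH, rt
Reagents that add atoms: none
Why: Hydrogenolysis of both aryl benzyl ethers; the tetrasubstituted C2=C3 bond of the pyranone and the methyl ethers should not react under these conditions.

## Compound list

1 | 4-(benzyloxy)-3-methoxybenzaldehyde | COc1cc(C=O)ccc1OCc1ccccc1 | starting material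
2 | 4-(benzyloxy)-3-methoxyphenyl formate | COc1cc(OC=O)ccc1OCc1ccccc1 | intermediate (not isolated)
3 | 4-(benzyloxy)-3-methoxyphenol | COc1cc(O)ccc1OCc1ccccc1 | intermediate
4 | 1-(benzyloxy)-2,4-dimethoxybenzene | COc1ccc(OCc2ccccc2)c(OC)c1 | intermediate
5 | methoxyacetyl chloride | COCC(Cl)=O | starting material
6 | 1-[5-(benzyloxy)-2,4-dimethoxyphenyl]-2-methoxyethan-1-one | COCC(=O)c1cc(OCc2ccccc2)c(OC)cc1OC | intermediate
7 | N-{3-[5-(benzyloxy)-2,4-dimethoxyphenyl]-3-chloro-2-methoxyprop-2-en-1-ylidene}-N-methylmethanaminium chloride (geometry not defined) | COC(C=[N+](C)C)=C(Cl)c1cc(OCc2ccccc2)c(OC)cc1OC.[Cl-] | intermediate (not isolated)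
8 | 3-[5-(benzyloxy)-2,4-dimethoxyphenyl]-3-chloro-2-methoxyprop-2-enal (geometry not defined) | COC(C=O)=C(Cl)c1cc(OCc2ccccc2)c(OC)cc1OC | intermediate
9 | 3-[4-(benzyloxy)-3-methoxyphenoxy]-3-[5-(benzyloxy)-2,4-dimethoxyphenyl]-2-methoxyprop-2-enal (geometry not defined) | COC(C=O)=C(Oc1ccc(OCc2ccccc2)c(OC)c1)c1cc(OCc2ccccc2)c(OC)cc1OC | intermediate
10 | 3-[4-(benzyloxy)-3-methoxyphenoxy]-3-[5-(benzyloxy)-2,4-dimethoxyphenyl]-2-methoxyprop-2-enoic acid (geometry not defined) | COC(C(=O)O)=C(Oc1ccc(OCc2ccccc2)c(OC)c1)c1cc(OCc2ccccc2)c(OC)cc1OC | intermediate
11 | 3-[4-(benzyloxy)-3-methoxyphenoxy]-3-[5-(benzyloxy)-2,4-dimethoxyphenyl]-2-methoxyprop-2-enoic trifluoroacetic anhydride (geometry not defined) | COC(C(=O)OC(=O)C(F)(F)F)=C(Oc1ccc(OCc2ccccc2)c(OC)c1)c1cc(OCc2ccccc2)c(OC)cc1OC | intermediate (not isolated)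
12 | 6-(benzyloxy)-2-[5-(benzyloxy)-2,4-dimethoxyphenyl]-3,7-dimethoxy-4H-chromen-4-one | COc1cc(OC)c(-c2oc3cc(OC)c(OCc4ccccc4)cc3c(=O)c2OC)cc1OCc1ccccc1 | intermediate
13 | 6-hydroxy-2-(5-hydroxy-2,4-dimethoxyphenyl)-3,7-dimethoxy-4H-chromen-4-one | COc1cc(OC)c(-c2oc3cc(OC)c(O)cc3c(=O)c2OC)cc1O | target

## Step count and least certain steps

Total step count: 8. Longest linear sequence: 8 steps (1 → 3 → 4 → 6 → 8 → 9 → 10 → 12 → 13; 3 is also used as the second component of step 5).

**Step 7 (key step).** The most likely failure is capture of the acylium ion by the wrong nucleophile: closure on ring B, or participation of the 2'-methoxy oxygen followed by loss of its methyl group. The other risk is that the liberated acid cleaves the aryl vinyl ether or transfers a benzyl group before the ring closes. The cause is that the ion is strongly stabilised and therefore long-lived and selective only on thermodynamic grounds. A catalytic amount of a stronger Brønsted acid may also be needed to start ionisation. The fallback gives up closure at carbon and returns to closure at oxygen. It sets out from 3 and 4. Phenol 3 would be acylated with 5 under BF3·OEt2 (O-acylation and Fries shift to the carbon para to methoxy) to give 1-[5-(benzyloxy)-2-hydroxy-4-methoxyphenyl]-2-methoxyethan-1-one F1. Arene 4 would be formylated (POCl3, DMF) to 5-(benzyloxy)-2,4-dimethoxybenzaldehyde F2, which is the same compound as A2. Claisen–Schmidt condensation (KOH, EtOH) would give 1-[5-(benzyloxy)-2-hydroxy-4-methoxyphenyl]-3-[5-(benzyloxy)-2,4-dimethoxyphenyl]-2-methoxyprop-2-en-1-one F3. Oxidative cyclisation with catalytic I2 in DMSO at 120 °C (oxa-Michael addition and dehydrogenation) would rejoin the route at 12.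

**Step 4.** The most likely failure is that the sequence stalls after C-formylation at the enaminone stage, or that the chlorophosphorus medium attacks the electron-rich ring or its ethers at the temperature needed for the chloride exchange. The cause is that the α-methoxy ketone is a less reactive enol than a simple aryl methyl ketone. The fallback introduces C4 by base-mediated carboxylation and sets out from 6. Ketone 6 with NaH and dimethyl carbonate would give methyl 3-[5-(benzyloxy)-2,4-dimethoxyphenyl]-2-methoxy-3-oxopropanoate F4. Its enol would be converted with oxalyl chloride and DMF into methyl 3-[5-(benzyloxy)-2,4-dimethoxyphenyl]-3-chloro-2-methoxyprop-2-enoate F5. Substitution with 3 (K2CO3, DMF, heating) would give methyl 3-[4-(benzyloxy)-3-methoxyphenoxy]-3-[5-(benzyloxy)-2,4-dimethoxyphenyl]-2-methoxyprop-2-enoate F6. Hydrolysis with LiOH would rejoin the route at 10 and make step 6 unnecessary.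

**Step 5.** The most likely failure is slow addition of the phenoxide at C2, allowing hydrolysis or self-condensation of the chloro aldehyde to compete. The cause is that C2 is deactivated by the C3 methoxy group and by the dialkoxyaryl ring and is fully substituted. The fallback reverses the order of bond formation, so that the O1–C2 bond is made last and intramolecularly. It sets out from 8 and 3. Pinnick oxidation of 8 would give 3-[5-(benzyloxy)-2,4-dimethoxyphenyl]-3-chloro-2-methoxyprop-2-enoic acid F7, the same compound as A10. Carbodiimide esterification with 3 would give 4-(benzyloxy)-3-methoxyphenyl 3-[5-(benzyloxy)-2,4-dimethoxyphenyl]-3-chloro-2-methoxyprop-2-enoate F8. Fries rearrangement (TiCl4 or photochemical) to the carbon para to methoxy would give 1-[5-(benzyloxy)-2-hydroxy-4-methoxyphenyl]-3-[5-(benzyloxy)-2,4-dimethoxyphenyl]-3-chloro-2-methoxyprop-2-en-1-one F9. With K2CO3 its phenoxide should displace chloride in a six-membered addition–elimination and rejoin the route at 12.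

**Step 3.** The most likely failure is Lewis-acid cleavage of the benzyl ether, or chelation-assisted loss of the methyl group ortho to the new ketone, during or after acylation. The cause is that the product binds the Lewis acid through the carbonyl and the neighbouring ether oxygens. The fallback inverts the polarity and sets out from 4. Bromination with NBS would give 1-(benzyloxy)-5-bromo-2,4-dimethoxybenzene F10. Bromine–lithium exchange with n-BuLi at −78 °C and acylation of the aryllithium with N,2-dimethoxy-N-methylacetamide would rejoin the route at 6 without any Lewis acid.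

## Further compounds

F1 | step 7 | 1-[5-(benzyloxy)-2-hydroxy-4-methoxyphenyl]-2-methoxyethan-1-one | COCC(=O)c1cc(OCc2ccccc2)c(OC)cc1O
F2 | step 7 | 5-(benzyloxy)-2,4-dimethoxybenzaldehyde | COc1cc(OC)c(OCc2ccccc2)cc1C=O
F3 | step 7 | 1-[5-(benzyloxy)-2-hydroxy-4-methoxyphenyl]-3-[5-(benzyloxy)-2,4-dimethoxyphenyl]-2-methoxyprop-2-en-1-one (geometry not defined) | COC(=Cc1cc(OCc2ccccc2)c(OC)cc1OC)C(=O)c1cc(OCc2ccccc2)c(OC)cc1O
F4 | step 4 | methyl 3-[5-(benzyloxy)-2,4-dimethoxyphenyl]-2-methoxy-3-oxopropanoate | COC(C(=O)OC)C(=O)c1cc(OCc2ccccc2)c(OC)cc1OC
F5 | step 4 | methyl 3-[5-(benzyloxy)-2,4-dimethoxyphenyl]-3-chloro-2-methoxyprop-2-enoate (geometry not defined) | COC(C(=O)OC)=C(Cl)c1cc(OCc2ccccc2)c(OC)cc1OC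
F6 | step 4 | methyl 3-[4-(benzyloxy)-3-methoxyphenoxy]-3-[5-(benzyloxy)-2,4-dimethoxyphenyl]-2-methoxyprop-2-enoate (geometry not defined) | COC(C(=O)OC)=C(Oc1ccc(OCc2ccccc2)c(OC)c1)c1cc(OCc2ccccc2)c(OC)cc1OC
F7 | step 5 | 3-[5-(benzyloxy)-2,4-dimethoxyphenyl]-3-chloro-2-methoxyprop-2-enoic acid (geometry not defined) | COC(C(=O)O)=C(Cl)c1cc(OCc2ccccc2)c(OC)cc1OC
F8 | step 5 | 4-(benzyloxy)-3-methoxyphenyl 3-[5-(benzyloxy)-2,4-dimethoxyphenyl]-3-chloro-2-methoxyprop-2-enoate (geometry not defined) | COC(C(=O)Oc1ccc(OCc2ccccc2)c(OC)c1)=C(Cl)c1cc(OCc2ccccc2)c(OC)cc1OC
F9 | step 5 | 1-[5-(benzyloxy)-2-hydroxy-4-methoxyphenyl]-3-[5-(benzyloxy)-2,4-dimethoxyphenyl]-3-chloro-2-methoxyprop-2-en-1-one (geometry not defined) | COC(C(=O)c1cc(OCc2ccccc2)c(OC)cc1O)=C(Cl)c1cc(OCc2ccccc2)c(OC)cc1OC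
F10 | step 3 | 1-(benzyloxy)-5-bromo-2,4-dimethoxybenzene | COc1cc(OC)c(OCc2ccccc2)cc1Br
A1 | alternative 1 | 1-[5-(benzyloxy)-2-hydroxy-4-methoxyphenyl]ethan-1-one | CC(=O)c1cc(OCc2ccccc2)c(OC)cc1O
A2 | alternative 1 | 5-(benzyloxy)-2,4-dimethoxybenzaldehyde | COc1cc(OC)c(OCc2ccccc2)cc1C=O
A3 | alternative 1 | (E)-1-[5-(benzyloxy)-2-hydroxy-4-methoxyphenyl]-3-[5-(benzyloxy)-2,4-dimethoxyphenyl]prop-2-en-1-one | O=C(/C=C/c1cc(OCc2ccccc2)c(OC)cc1OC)c1cc(OCc2ccccc2)c(OC)cc1O
A4 | alternative 1 | 6-(benzyloxy)-2-[5-(benzyloxy)-2,4-dimethoxyphenyl]-3-hydroxy-7-methoxy-4H-chromen-4-one | COc1cc(OC)c(-c2oc3cc(OC)c(OCc4ccccc4)cc3c(=O)c2O)cc1OCc1ccccc1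
A5 | alternative 2 | methoxymalonyl dichloride | COC(C(Cl)=O)C(Cl)=O
A6 | alternative 2 | 1,3-bis[5-(benzyloxy)-2,4-dimethoxyphenyl]-2-methoxypropane-1,3-dione | COC(C(=O)c1cc(OCc2ccccc2)c(OC)cc1OC)C(=O)c1cc(OCc2ccccc2)c(OC)cc1OC
A7 | alternative 2 | 6-(benzyloxy)-4-hydroxy-3,7-dimethoxy-2H-chromen-2-one | COc1cc2oc(=O)c(OC)c(O)c2cc1OCc1ccccc1
A8 | alternative 3 | 4-(benzyloxy)-5-methoxy-2-(trimethylsilyl)phenyl trifluoromethanesulfonate | COc1cc(OS(=O)(=O)C(F)(F)F)c([Si](C)(C)C)cc1OCc1ccccc1
A9 | alternative 3 | 4-(benzyloxy)-5-methoxybenzyne (1-(benzyloxy)-2-methoxy-4,5-didehydrobenzene) | COC1=CC#CC=C1OCc1ccccc1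
A10 | alternative 3 | 3-[5-(benzyloxy)-2,4-dimethoxyphenyl]-3-chloro-2-methoxyprop-2-enoic acid (geometry not defined) | COC(C(=O)O)=C(Cl)c1cc(OCc2ccccc2)c(OC)cc1OC
A11 | alternative 3 | 7-(benzyloxy)-2-[5-(benzyloxy)-2,4-dimethoxyphenyl]-3,6-dimethoxy-4H-chromen-4-one | COc1cc(OC)c(-c2oc3cc(OCc4ccccc4)c(OC)cc3c(=O)c2OC)cc1OCc1ccccc1
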